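## The problem

The target 27 is a heliangolide-type germacranolide: a ten-membered carbocycle with a (Z)-C4=C5 alkene, a C1–C10 epoxide in which C9 and C2 are trans, and an α-methylene-γ-lactone trans-fused across C6–C7. Five stereocentres (1R, 6R, 7R, 8R, 10S) must be set. C7 and C8 are vicinal and can be made together in the open chain; the epoxide pair C1/C10 is remote from them and needs reagent control; C6 adjoins C7 and can be left to substrate control. The primary acetate at C14, the methacrylate at C8 and the lactone rule out any late saponification. The two acrylate units, the epoxide (prone to acid-induced transannular opening by C4=C5) and the allylic lactone forbid strong acid, strong base, hydride and hydrogenation near the end. The C8 oxygen and the C12 carboxyl would close readily to an unwanted 8,12-lactone, so C8 must be acylated before the acid is freed. The feature that invites a short endgame is that C6 is both allylic to C4=C5 and γ to the C12 carboxyl of the 6-deoxy seco acid 26; once C1=C10 is epoxidised, C6–H is the only allylic C–H bond from which a five-membered lactone can form.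

## Retrosynthesis

**27 ⇒ 26 (C6–O).** The lactone C6–O bond is cut, leaving seco acid 26, to be closed by palladium-catalysed allylic C–H lactonisation. The neighbouring choice, carrying a C6 hydroxyl through the route, would add a fourth oxygen function to differentiate and a stereocentre to set early. This cut removes one ring and one stereocentre and leaves nothing to do after it. It asks for C6 over C3 and C15, retention of the Z alkene, trans fusion and survival of the epoxide. To help it, the acid is liberated under neutral conditions just before, no external acid is added, and C1=C10 is already epoxidised.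

**26 ⇒ 25 ⇒ 24 ⇒ 23 (ester, acetate, epoxide).** The acid is masked as the 2-(trimethylsilyl)ethyl ester 25: hydroxide would also take the acetate, acid would open the epoxide, and an allyl ester would not survive the zerovalent palladium of the ring closure. The acetate comes from alcohol 24, and the epoxide from allylic alcohol 23 by Sharpless epoxidation, which gives reagent control over the remote C1/C10 pair. Epoxidation is placed after ring closure because the open-chain precursor is a 1,3-diene, and a vinyl epoxide would not survive hydroboration or zerovalent palladium.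

**23 ⇒ 22 ⇒ 20 (C3–C4, ring).** The ring is opened at the sp3–sp2 bond C3–C4: the terminal CH2 of the diene in 20 is hydroborated to borane 21 and coupled with the (Z)-vinyl iodide (B-alkyl Suzuki–Miyaura). No stereocentre is formed and both alkene geometries are fixed beforehand. Closing at C7–C8 instead would create two stereocentres under uncertain macrocyclic control. The forward step must close a medium ring faster than side reactions of the vinylpalladium species.

**20 ⇒ 19 ⇒ 18 ⇒ 17 ⇒ 16 (C4=C5 and C1–C2).** The Z-iodoalkene comes from aldehyde 19 by Stork–Zhao olefination, which places iodine cis to the chain. Aldehyde 19 comes from silyl ether 17 via alcohol 18, and the vinyl group at C1 of 17 from vinyl iodide 16 by Stille coupling. The C1 iodide is consumed before the C4 iodide is made, so the two never coexist.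

**16 ⇒ 15 ⇒ 7 + 13 (C7–C8).** The C7–C8 bond is cut to aldehyde 13 and allylboronate 7. A closed chair transition state turns the chain cis to CH2B into the syn C7/C8 relation, and a chiral phosphoric acid selects the aldehyde face, so both centres arise in one catalyst-controlled step. A metal-mediated Barbier reaction of the corresponding bromide would give the same syn adduct only as a racemate. Alcohol 15 is acylated at once to 16, which installs the final C8 ester and blocks the 8,12-lactone.

**7 ⇒ 6 ⇒ 5 ⇒ 3 + 4.** The boronate comes from acetate 6 by copper-catalysed SN2′ borylation, and 6 from the Morita–Baylis–Hillman alcohol 5 of acrylate 3 and aldehyde 4. Ester 3 is made from 1 and 2. The saturated aldehyde 4 is used because the β,γ-unsaturated aldehyde that would carry C4=C5 directly would not survive the amine catalyst.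

**13 ⇒ 11 ⇒ 10 ⇒ 8.** Aldehyde 13 comes from oxidative cleavage of the allyl group of 11, the PMB ether of 10. Iodo alcohol 10 comes from anti-allylmagnesiation and iodinolysis of propargyl alcohol 8, which puts iodine cis to CH2OH. This geometry later becomes C2 cis to C14 and hence the trans C9/C2 relation of the epoxide.

## Roads not taken

**Alternative 1:** The ring would be opened at C2–C3. Pd(PPh3)4 ionises a C5 allylic carbonate to a 2-methyl-π-allyl complex, and a phenylsulfonyl carbanion at C2 (NaH) attacks C3, closing the ring with the alkene at C4=C5 to give A1.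
- Merits: a known reaction type for medium rings; convergent with respect to the C5 epimers; the C6 oxygen is present from the start, so no C–H oxidation is needed.
- Weak points: the Z alkene requires the less stable anti π-allyl isomer, and attack at C5 competes. A1 still needs desulfonylation, lactonisation, α-methylenation, epoxidation, several deprotections and two acylations, about ten steps.
- Comparison: Alternative 1 is better in the precedent of its key step and in the certainty of the C6 oxygen. The chosen plan sets against this alkene geometries fixed before ring closure and an endgame with no step after the key reaction.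

**Alternative 2:** Ring and oxirane would form together. KN(SiMe3)2 deprotonates a C1 diphenylsulfonium salt, the ylide adds to a C10 ketone, and the betaine closes to the epoxide, giving A2.
- Merits: one step makes the C1–C10 bond, the ring and two stereocentres; the C6 oxygen is in place.
- Weak points: a ten-membered Corey–Chaykovsky closure has no close precedent. The epoxide configuration rests on the ring-closing transition state with no reagent control. The α-alkoxy ketone can enolise and the sulfonium salt can eliminate. Oxidation at C12, lactonisation and acylations remain.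
- Comparison: both key steps are new. Alternative 2 is better in that failure would show early on cheap material, whereas the chosen key step is tested only at the end. The chosen plan sets against this reagent control of the epoxide and a conventional ring closure.

**Alternative 3:** A cyclohexene from the terpene pool, bearing two trans alkenyl groups and a tertiary alkoxide, would be expanded by an anionic oxy-Cope rearrangement (KH, 18-crown-6). C8–C9 forms, C1–C6 breaks, and dienone A3 results.
- Merits: the best-precedented entry to cyclodeca-1,5-dienes; ring strain is bypassed; the chair transition state transmits stereochemistry; the route to A3 is short.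
- Weak points: A3 has only the C8 stereocentre. The C7 side chain must be added by enolate chemistry and the C6 ketone reduced, setting C6 and C7 in a flexible ring. The Z geometry of the enone depends on the course of the rearrangement. Epoxidation and protecting-group exchange follow.
- Comparison: Alternative 3 is clearly better at making the ring and reaches the C6 oxygen without C–H activation. The chosen plan sets against this catalyst-controlled C7/C8 before ring closure and no redox or protecting-group step after the key reaction.

Key step: step 19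

Assumption: the (S)-enantiomer of the phosphoric acid catalyst is taken to send the allyl unit to the Si face of the aldehyde, by analogy with pinacol allyl- and crotylboronates; if the sense is opposite, the (R)-catalyst is used.

## Route

Step 1
Reactants: 1 acryloyl chloride; 2 2-(trimethylsilyl)ethanol
Product: 3 2-(trimethylsilyl)ethyl acrylate
Conditions: Et3N, CH2Cl2, 0 °C, trace BHT
Reagents that add atoms: none
Why: Acylation of the alcohol by the acid chloride; this ester is chosen because fluoride removes it at the end without touching acetate, methacrylate or epoxide.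

Step 2
Reactants: 3 2-(trimethylsilyl)ethyl acrylate; 4 3-[(tert-butyldimethylsilyl)oxy]propanal
Product: 5 Morita–Baylis–Hillman alcohol (racemic)
Conditions: DABCO (0.3 equiv), neat, rt, 3–5 d
Reagents that add atoms: none
Why: Morita–Baylis–Hillman reaction (amine adds to the acrylate, the enolate adds to the aldehyde, the amine is eliminated); the carbinol centre is racemic and is erased in step 4.

Step 3
Reactants: 5 Morita–Baylis–Hillman alcohol
Product: 6 allylic acetate (racemic)
Conditions: Ac2O, pyridine, DMAP (cat.), CH2Cl2, 0 °C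
Reagents that add atoms: acetic anhydride, CC(=O)OC(C)=O
Why: Standard acylation; it supplies the leaving group for the SN2′ step.

Step 4
Reactants: 6 allylic acetate
Product: 7 (2E)-allylboronate
Conditions: B2pin2, CuCl (10 mol%), LiCl, KOAc, DMF, rt
Reagents that add atoms: bis(pinacolato)diboron, CC1(C)OB(OC1(C)C)B1OC(C)(C)C(C)(C)O1
Why: Copper-catalysed SN2′ borylation of a Morita–Baylis–Hillman acetate (borylcopper adds to the CH2 terminus, acetate leaves); the enoate forms with the chain trans to the ester, that is cis to CH2B, the geometry that leads to the syn adduct.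

Step 5
Reactants: 8 prop-2-yn-1-ol
Product: 10 (2Z)-2-(iodomethylidene)pent-4-en-1-ol, via vinylmagnesium alkoxide 9 (not isolated)
Conditions: allylmagnesium bromide (3 equiv), Et2O, 0 °C to rt; then iodine, THF, −78 to 0 °C
Reagents that add atoms: allylmagnesium bromide, C=CC[Mg]Br; iodine, [I][I]
Why: Anti-carbomagnesiation of the propargylic alkoxide puts allyl on the internal carbon and magnesium on the terminal carbon, held cis to CH2O by chelation; iodinolysis with retention gives iodine cis to CH2OH.

Step 6
Reactants: 10 (2Z)-2-(iodomethylidene)pent-4-en-1-ol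
Product: 11 PMB ether
Conditions: NaH, 4-methoxybenzyl chloride, Bu4NI (cat.), THF/DMF, 0 °C to rt
Reagents that add atoms: 4-methoxybenzyl chloride, COc1ccc(CCl)cc1
Why: Williamson etherification; as an allylic ether the PMB group is inert to zerovalent palladium and is later removed under neutral oxidative conditions.

Step 7
Reactants: 11 PMB ether
Product: 13 β,γ-unsaturated aldehyde, via diol 12 (not isolated)
Conditions: OsO4 (2 mol%), N-methylmorpholine N-oxide, acetone/H2O, 0 °C; then NaIO4, THF/pH 7 buffer, 0 °C; used at once
Reagents that add atoms: osmium tetroxide, O=[Os](=O)(=O)=O; N-methylmorpholine N-oxide, C[N+]1([O-])CCOCC1; water, O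
Why: Osmium-catalysed dihydroxylation selects the monosubstituted terminal alkene over the iodine-bearing trisubstituted one, and periodate cleaves the diol; the aldehyde is not stored because it can slip into conjugation.

Step 8
Reactants: 7 (2E)-allylboronate; 13 aldehyde
Product: 15 syn homoallylic alcohol, via pinacol borate 14 (not isolated)
Conditions: (S)-TRIP [(S)-3,3′-bis(2,4,6-triisopropylphenyl)-1,1′-binaphthyl-2,2′-diyl hydrogen phosphate] (10 mol%), 4 Å MS, toluene, −30 to 0 °C; cold aq. NaHCO3
Reagents that add atoms: none
Why: Chiral phosphoric acid-catalysed allylboration through a closed chair transition state: the chain cis to CH2B sits axial and gives the syn C7/C8 relation, and the catalyst directs attack to the Si face of the aldehyde, giving (3R,4R), which is 7R,8R in target numbering.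

Step 9
Reactants: 15 homoallylic alcohol
Product: 16 methacrylate
Conditions: methacrylic anhydride, Et3N, DMAP, CH2Cl2, 0 °C to rt, trace BHT
Reagents that add atoms: methacrylic anhydride, C=C(C)C(=O)OC(=O)C(C)=C
Why: DMAP-catalysed acylation of the secondary alcohol; it installs the final C8 ester and, done at once, blocks closure of the γ-hydroxy ester to the 8,12-lactone.

Step 10
Reactants: 16 methacrylate
Product: 17 (Z)-diene
Conditions: tributyl(vinyl)stannane, Pd2(dba)3 (2.5 mol%), AsPh3 (10 mol%), CuI (10 mol%), DMF, rt
Reagents that add atoms: tributyl(vinyl)stannane, C=C[Sn](CCCC)(CCCC)CCCC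
Why: Stille coupling with retention of alkene geometry; palladium at C1 is trans to the chain that carries the acrylate units, so no ring-forming Heck insertion is possible, and the fully substituted diene terminus makes the product a poor Diels–Alder diene.

Step 11
Reactants: 17 diene
Product: 18 primary alcohol
Conditions: camphorsulfonic acid (10 mol%), MeOH/CH2Cl2 (1:1), 0 °C
Reagents that add atoms: none
Why: Acid-catalysed methanolysis of the primary TBS ether; the PMB ether, the C–Si bond of the silylethyl ester and the carboxylic esters are stable under these conditions.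

Step 12
Reactants: 18 primary alcohol
Product: 19 aldehyde
Conditions: Dess–Martin periodinane, pyridine, CH2Cl2, 0 °C to rt
Reagents that add atoms: none
Why: Dess–Martin oxidation under buffered conditions; the carbon next to the new aldehyde (C6) is a CH2 group, so nothing can epimerise.

Step 13
Reactants: 19 aldehyde
Product: 20 (Z)-vinyl iodide
Conditions: EtPPh3I, n-BuLi, THF, 0 °C; iodine, −78 °C; NaN(SiMe3)2, −78 to −20 °C; then 19, −78 °C
Reagents that add atoms: (1-iodoethylidene)triphenylphosphorane, CC(I)=P(c1ccccc1)(c1ccccc1)c1ccccc1, made in the flask from ethyltriphenylphosphonium iodide, CC[P+](c1ccccc1)(c1ccccc1)c1ccccc1.[I-], and iodine, [I][I]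
Why: Stork–Zhao olefination: the non-stabilised α-iodo ylide gives the Z-iodoalkene (iodine cis to the chain) under kinetic control and at −78 °C reacts with the aldehyde far faster than with the acrylate esters; this fixes the C4=C5 geometry.

Step 14
Reactants: 20 (Z)-vinyl iodide
Product: 22 ten-membered diene, via B-alkyl-9-BBN borane 21 (not isolated)
Conditions: 9-BBN (1.5 equiv), THF, 0 °C to rt; then slow addition to Pd(dppf)Cl2 (10 mol%), AsPh3 (10 mol%), Cs2CO3 (3 equiv), DMF/THF/H2O, rt, 2 mM
Reagents that add atoms: none
Why: 9-BBN adds to the monosubstituted diene terminus (the electron-poor 1,1-disubstituted acrylate alkenes react far more slowly), and intramolecular B-alkyl Suzuki–Miyaura coupling closes C3–C4 with retention at both alkenes; room temperature and iodide-bound neutral palladium keep insertion of C11=C13 slow.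

Step 15
Reactants: 22 ten-membered diene
Product: 23 allylic alcohol
Conditions: DDQ (1.3 equiv), CH2Cl2/pH 7 phosphate buffer (10:1), 0 °C
Reagents that add atoms: none
Why: Oxidative PMB cleavage by benzylic hydride abstraction in a neutral medium; the isolated trisubstituted alkenes and the esters are not affected.

Step 16
Reactants: 23 allylic alcohol
Product: 24 epoxy alcohol
Conditions: Ti(OiPr)4 (20 mol%), L-(+)-diethyl tartrate (24 mol%), tert-butyl hydroperoxide, 4 Å MS, CH2Cl2, −20 °C
Reagents that add atoms: tert-butyl hydroperoxide, CC(C)(C)OO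
Why: Sharpless asymmetric epoxidation touches only the alkene of the allylic alcohol (C1=C10); L-(+)-tartrate delivers oxygen to the face that gives 1R,10S, and the trans relation of C9 and C2 is inherited from the alkene.

Step 17
Reactants: 24 epoxy alcohol
Product: 25 epoxy acetate
Conditions: Ac2O, pyridine, DMAP (cat.), CH2Cl2, 0 °C
Reagents that add atoms: acetic anhydride, CC(=O)OC(C)=O
Why: Acetylation of the primary alcohol under mildly basic conditions that the epoxide tolerates.

Step 18
Reactants: 25 epoxy acetate
Product: 26 seco acid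
Conditions: TASF [tris(dimethylamino)sulfonium difluorotrimethylsilicate] (3 equiv), DMF, 0 °C to rt; pH 5 phosphate buffer; used directly
Reagents that add atoms: none
Why: Fluoride attacks silicon and the 2-(trimethylsilyl)ethyl ester fragments with loss of ethene; the conditions are anhydrous and non-hydrolytic, so acetate, methacrylate and epoxide remain.

Step 19
Reactants: 26 seco acid
Product: 27 target, (1R,4Z,6R,7R,8R,10S)-14-acetoxy-1,10-epoxy-8-(methacryloyloxy)germacra-4,11(13)-dien-12,6-olide
Conditions: Pd(OAc)2/1,2-bis(phenylsulfinyl)ethane (20 mol%), benzoquinone (2 equiv), 1,4-dioxane, 45 °C, 5 mM, no added acid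
Reagents that add atoms: none
Why: Proposed new method: Pd(OAc)2 exchanges an acetate for the C12 carboxylate of 26, divalent palladium binds C4=C5, and carboxylate-assisted cleavage of the C6–H bond (six-membered array O···H–C6–C7–C11–C12) gives a π-allylpalladium carboxylate over C4–C5–C6; benzoquinone-promoted C–O bond formation at C6 closes the lactone, and benzoquinone reoxidises zerovalent palladium. The closest known reaction type is the palladium/bis-sulfoxide-catalysed allylic C–H oxidative lactonisation and macrolactonisation of terminal alkenes bearing tethered carboxylic acids; its use on an internal trisubstituted ring alkene is the unprecedented part. The one ring closed is the γ-lactone, formed 5-exo at the allyl terminus (ring atoms O, C12, C11, C7, C6), whereas attack at C4 would need a seven-membered ring. The new stereocentre C6 is controlled by C7: the palladium-bound carboxylate reaches C6 only from the face that places C5 and C8 trans on the five-membered ring, which gives the trans-fused 6R lactone. Selectivity for C6 over C3 and C15 rests on the tether, since only C6–H lies within reach of the internal base and allyl units through C15 or C3 could close only to six-membered or larger rings, and on the earlier epoxidation of C1=C10, which leaves no second allylic system. The Z geometry of C4=C5 is kept because the ring holds C3 anti on the allyl unit and the σ-bond at tertiary C4 needed for isomerisation is disfavoured. The electron-poor methacrylate and C11=C13 alkenes do not bind the electrophilic catalyst, and the absence of added acid protects the epoxide.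

## Compound list

1 | prop-2-enoyl chloride | C=CC(=O)Cl | starting material
2 | 2-(trimethylsilyl)ethan-1-ol | C[Si](C)(C)CCO | starting material
3 | 2-(trimethylsilyl)ethyl prop-2-enoate | C=CC(=O)OCC[Si](C)(C)C | intermediate
4 | 3-[(tert-butyldimethylsilyl)oxy]propanal | O=CCCO[Si](C)(C)C(C)(C)C | starting material
5 | 2-(trimethylsilyl)ethyl 5-[(tert-butyldimethylsilyl)oxy]-3-hydroxy-2-methylidenepentanoate (racemic) | C=C(C(=O)OCC[Si](C)(C)C)C(O)CCO[Si](C)(C)C(C)(C)C | intermediate
6 | 2-(trimethylsilyl)ethyl 3-(acetyloxy)-5-[(tert-butyldimethylsilyl)oxy]-2-methylidenepentanoate (racemic) | C=C(C(=O)OCC[Si](C)(C)C)C(OC(C)=O)CCO[Si](C)(C)C(C)(C)C | intermediate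
7 | 2-(trimethylsilyl)ethyl (2E)-5-[(tert-butyldimethylsilyl)oxy]-2-[(4,4,5,5-tetramethyl-1,3,2-dioxaborolan-2-yl)methyl]pent-2-enoate | CC1(C)OB(C/C(C(=O)OCC[Si](C)(C)C)=C\CCO[Si](C)(C)C(C)(C)C)OC1(C)C | intermediate
8 | prop-2-yn-1-ol | C#CCO | starting material
9 | bromomagnesium (2Z)-3-(bromomagnesio)-2-(prop-2-en-1-yl)prop-2-en-1-olate | C=CC/C(CO[Mg]Br)=C/[Mg]Br | intermediate (not isolated)
10 | (2Z)-2-(iodomethylidene)pent-4-en-1-ol | C=CC/C(CO)=C/I | intermediate
11 | 1-({[(2Z)-2-(iodomethylidene)pent-4-en-1-yl]oxy}methyl)-4-methoxybenzene | C=CC/C(=C/I)COCc1ccc(OC)cc1 | intermediate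
12 | (4Z)-5-iodo-4-{[(4-methoxybenzyl)oxy]methyl}pent-4-ene-1,2-diol (racemic) | OCC(O)C/C(=C/I)COCc1ccc(OC)cc1 | intermediate (not isolated)
13 | (3Z)-4-iodo-3-{[(4-methoxybenzyl)oxy]methyl}but-3-enal | O=CC/C(=C/I)COCc1ccc(OC)cc1 | intermediate
14 | 2-(trimethylsilyl)ethyl (3R,4R,6Z)-3-{2-[(tert-butyldimethylsilyl)oxy]ethyl}-7-iodo-6-{[(4-methoxybenzyl)oxy]methyl}-2-methylidene-4-[(4,4,5,5-tetramethyl-1,3,2-dioxaborolan-2-yl)oxy]hept-6-enoate | C=C(C(=O)OCC[Si](C)(C)C)[C@@H](CCO[Si](C)(C)C(C)(C)C)[C@H](OB1OC(C)(C)C(C)(C)O1)C/C(=C/I)COCc1ccc(OC)cc1 | intermediate (not isolated)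
15 | 2-(trimethylsilyl)ethyl (3R,4R,6Z)-3-{2-[(tert-butyldimethylsilyl)oxy]ethyl}-4-hydroxy-7-iodo-6-{[(4-methoxybenzyl)oxy]methyl}-2-methylidenehept-6-enoate | C=C(C(=O)OCC[Si](C)(C)C)[C@@H](CCO[Si](C)(C)C(C)(C)C)[C@H](O)C/C(=C/I)COCc1ccc(OC)cc1 | intermediate
16 | 2-(trimethylsilyl)ethyl (3R,4R,6Z)-3-{2-[(tert-butyldimethylsilyl)oxy]ethyl}-7-iodo-6-{[(4-methoxybenzyl)oxy]methyl}-2-methylidene-4-[(2-methylprop-2-enoyl)oxy]hept-6-enoate | C=C(C(=O)OCC[Si](C)(C)C)[C@@H](CCO[Si](C)(C)C(C)(C)C)[C@H](OC(=O)C(C)=C)C/C(=C/I)COCc1ccc(OC)cc1 | intermediate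
17 | 2-(trimethylsilyl)ethyl (3R,4R,6Z)-3-{2-[(tert-butyldimethylsilyl)oxy]ethyl}-6-{[(4-methoxybenzyl)oxy]methyl}-2-methylidene-4-[(2-methylprop-2-enoyl)oxy]nona-6,8-dienoate | C=C(C(=O)OCC[Si](C)(C)C)[C@@H](CCO[Si](C)(C)C(C)(C)C)[C@H](OC(=O)C(C)=C)C/C(=C/C=C)COCc1ccc(OC)cc1 | intermediate
18 | 2-(trimethylsilyl)ethyl (3R,4R,6Z)-3-(2-hydroxyethyl)-6-{[(4-methoxybenzyl)oxy]methyl}-2-methylidene-4-[(2-methylprop-2-enoyl)oxy]nona-6,8-dienoate | C=C(C(=O)OCC[Si](C)(C)C)[C@@H](CCO)[C@H](OC(=O)C(C)=C)C/C(=C/C=C)COCc1ccc(OC)cc1 | intermediate
19 | 2-(trimethylsilyl)ethyl (3R,4R,6Z)-6-{[(4-methoxybenzyl)oxy]methyl}-2-methylidene-4-[(2-methylprop-2-enoyl)oxy]-3-(2-oxoethyl)nona-6,8-dienoate | C=C(C(=O)OCC[Si](C)(C)C)[C@@H](CC=O)[C@H](OC(=O)C(C)=C)C/C(=C/C=C)COCc1ccc(OC)cc1 | intermediate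
20 | 2-(trimethylsilyl)ethyl (3R,4R,6Z)-3-[(2Z)-3-iodobut-2-en-1-yl]-6-{[(4-methoxybenzyl)oxy]methyl}-2-methylidene-4-[(2-methylprop-2-enoyl)oxy]nona-6,8-dienoate | C=C(C(=O)OCC[Si](C)(C)C)[C@@H](C/C=C(\I)C)[C@H](OC(=O)C(C)=C)C/C(=C/C=C)COCc1ccc(OC)cc1 | intermediate
21 | 2-(trimethylsilyl)ethyl (3R,4R,6Z)-9-(9-borabicyclo[3.3.1]nonan-9-yl)-3-[(2Z)-3-iodobut-2-en-1-yl]-6-{[(4-methoxybenzyl)oxy]methyl}-2-methylidene-4-[(2-methylprop-2-enoyl)oxy]non-6-enoate | C=C(C(=O)OCC[Si](C)(C)C)[C@@H](C/C=C(\I)C)[C@H](OC(=O)C(C)=C)C/C(=C/CCB1C2CCCC1CCC2)COCc1ccc(OC)cc1 | intermediate (not isolated)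
22 | 2-(trimethylsilyl)ethyl 2-[(1R,3Z,7Z,10R)-8-{[(4-methoxybenzyl)oxy]methyl}-4-methyl-10-[(2-methylprop-2-enoyl)oxy]cyclodeca-3,7-dien-1-yl]prop-2-enoate | C=C(C)C(=O)O[C@@H]1C/C(COCc2ccc(OC)cc2)=C/CC/C(C)=C\C[C@@H]1C(=C)C(=O)OCC[Si](C)(C)C | intermediate
23 | 2-(trimethylsilyl)ethyl 2-[(1R,3Z,7Z,10R)-8-(hydroxymethyl)-4-methyl-10-[(2-methylprop-2-enoyl)oxy]cyclodeca-3,7-dien-1-yl]prop-2-enoate | C=C(C)C(=O)O[C@@H]1C/C(CO)=C/CC/C(C)=C\C[C@@H]1C(=C)C(=O)OCC[Si](C)(C)C | intermediate
24 | 2-(trimethylsilyl)ethyl 2-[(1R,4Z,7R,8R,10S)-10-(hydroxymethyl)-4-methyl-8-[(2-methylprop-2-enoyl)oxy]-11-oxabicyclo[8.1.0]undec-4-en-7-yl]prop-2-enoate | C=C(C)C(=O)O[C@@H]1C[C@@]2(CO)O[C@@H]2CC/C(C)=C\C[C@@H]1C(=C)C(=O)OCC[Si](C)(C)C | intermediate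
25 | 2-(trimethylsilyl)ethyl 2-[(1R,4Z,7R,8R,10S)-10-[(acetyloxy)methyl]-4-methyl-8-[(2-methylprop-2-enoyl)oxy]-11-oxabicyclo[8.1.0]undec-4-en-7-yl]prop-2-enoate | C=C(C)C(=O)O[C@@H]1C[C@@]2(COC(C)=O)O[C@@H]2CC/C(C)=C\C[C@@H]1C(=C)C(=O)OCC[Si](C)(C)C | intermediate
26 | 2-[(1R,4Z,7R,8R,10S)-10-[(acetyloxy)methyl]-4-methyl-8-[(2-methylprop-2-enoyl)oxy]-11-oxabicyclo[8.1.0]undec-4-en-7-yl]prop-2-enoic acid (6-deoxy seco acid) | C=C(C)C(=O)O[C@@H]1C[C@@]2(COC(C)=O)O[C@@H]2CC/C(C)=C\C[C@@H]1C(=C)C(=O)O | intermediate
27 | (1R,4Z,6R,7R,8R,10S)-14-acetoxy-1,10-epoxy-8-(methacryloyloxy)germacra-4,11(13)-dien-12,6-olide (CNP0150481.2) | C=C(C)C(=O)O[C@@H]1C[C@@]2(COC(C)=O)O[C@@H]2CC/C(C)=C\[C@H]2OC(=O)C(=C)[C@@H]21 | target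

## Step count and risks

Total step count: 19. Longest linear sequence: 16 steps (steps 1–4, then 8–19). The label for a new method is carried by step 19 only.

**Step 19 (key step).** What may go wrong:
- C–H cleavage at C15 or C3 instead of C6, which would lead to a six-membered lactone at C5 or to a diene;
- slow C–H cleavage, because internal trisubstituted alkenes bind the sulfoxide-ligated catalyst poorly;
- Lewis-acid opening of the epoxide with transannular attack by C4=C5;
- loss of the Z geometry through the π-allyl intermediate.

Fallback with known chemistry, from 19 back to 27: the C6 oxygen is introduced conventionally before the ring is closed. Aldehyde 19 is α-aminoxylated with nitrosobenzene under D-proline catalysis to the (6S)-anilinooxy aldehyde F1. F1 is taken directly into the iodo-olefination of step 13 to give the iodoalkene F2. CuSO4·5H2O in methanol cleaves the N–O bond to the allylic alcohol F3. Catalytic DBU then closes F3 onto the neighbouring ester, giving the trans-fused lactone F4 with loss of 2-(trimethylsilyl)ethanol. Hydroboration to the borane F5 and Suzuki ring closure as in step 14 give the macrocyclic lactone F6. DDQ frees the alcohol F7, Sharpless epoxidation with L-(+)-diethyl tartrate gives the epoxy alcohol F8, and acetylation gives 27.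

**Step 14 (ring closure).** What may go wrong: slow closure of the medium ring, so that oligomerisation, protodeboronation of 21, or insertion of C11=C13 into the C4–palladium bond can compete. That insertion would form a five-membered ring and is geometrically open because palladium at C4 is cis to C6.

Fallback, from 20 back to 22: a preformed alkylzinc replaces the borane and a Negishi coupling replaces the Suzuki coupling. Borane 21 is oxidised with NaBO3·4H2O to the primary alcohol F9. Iodine, PPh3 and imidazole convert it into the alkyl iodide F10. Zinc dust with LiCl in THF/DMA inserts into the sp3 C–I bond only. The alkylzinc iodide F11 is closed onto the vinyl iodide with Pd2(dba)3/SPhos at rt under high dilution to give 22.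

**Step 16 (epoxidation in the ring).** What may go wrong: the ring conformation rather than the tartrate may set the face, since the reagent must reach the outer face of a ring alkene whose two faces are unequally exposed. A mismatched case would show as low rate and poor selectivity.

Fallback, from 20 by way of F10 back to 25: epoxidation is moved in front of the ring closure, where the allylic alcohol is open-chain. DDQ converts F10 into the allylic alcohol F12. Sharpless epoxidation gives the epoxy alcohol F13, and acetylation gives the epoxy acetate F14. Zinc insertion to the alkylzinc iodide F15 and Negishi ring closure give 25.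

**Step 8 (allylboration).** What may go wrong:
- low reactivity of the ester-deactivated boronate toward the weak acid catalyst, with incomplete conversion or eroded enantioselectivity;
- closure of borate 14 onto the ester to the 8,12-lactone before work-up;
- drift of aldehyde 13 into conjugation.

Fallback, from 5 and 13 back to 16: NBS/Me2S converts 5 into the (2Z)-allylic bromide F16. Indium powder in THF/H2O couples F16 with 13 in a Barbier reaction, which should give the same syn adduct as a racemate, 15 together with its enantiomer F17. Burkholderia cepacia lipase with vinyl methacrylate then acylates the (R)-carbinol enantiomer and delivers 16 directly, leaving F17 behind. This costs at most half of the material.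

## Further compounds

F1 | step 19 | (6S)-6-(anilinooxy) derivative of aldehyde 19 | C=C(C(=O)OCC[Si](C)(C)C)[C@@H]([C@H](ONc1ccccc1)C=O)[C@H](OC(=O)C(C)=C)C/C(=C/C=C)COCc1ccc(OC)cc1
F2 | step 19 | 6-(anilinooxy) derivative of vinyl iodide 20 | C=C(C(=O)OCC[Si](C)(C)C)[C@@H]([C@H](ONc1ccccc1)/C=C(\I)C)[C@H](OC(=O)C(C)=C)C/C(=C/C=C)COCc1ccc(OC)cc1
F3 | step 19 | 6-hydroxy derivative of vinyl iodide 20 | C=C(C(=O)OCC[Si](C)(C)C)[C@@H]([C@H](O)/C=C(\I)C)[C@H](OC(=O)C(C)=C)C/C(=C/C=C)COCc1ccc(OC)cc1
F4 | step 19 | open-chain trans-6,12-lactone with Z-iodoalkene and diene | C=C1C(=O)O[C@H](/C=C(\I)C)[C@H]1[C@H](OC(=O)C(C)=C)C/C(=C/C=C)COCc1ccc(OC)cc1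
F5 | step 19 | B-alkyl-9-BBN borane of lactone F4 | C=C1C(=O)O[C@H](/C=C(\I)C)[C@H]1[C@H](OC(=O)C(C)=C)C/C(=C/CCB1C2CCCC1CCC2)COCc1ccc(OC)cc1
F6 | step 19 | macrocyclic 6,12-lactone, C14 PMB ether, C1=C10 alkene | C=C(C)C(=O)O[C@@H]1C/C(COCc2ccc(OC)cc2)=C/CC/C(C)=C\[C@H]2OC(=O)C(=C)[C@@H]21
F7 | step 19 | macrocyclic 6,12-lactone, C14 alcohol, C1=C10 alkene | C=C(C)C(=O)O[C@@H]1C/C(CO)=C/CC/C(C)=C\[C@H]2OC(=O)C(=C)[C@@H]21
F8 | step 19 | 14-deacetyl derivative of target 27 | C=C(C)C(=O)O[C@@H]1C[C@@]2(CO)O[C@@H]2CC/C(C)=C\[C@H]2OC(=O)C(=C)[C@@H]21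
F9 | step 14 | primary alcohol from oxidation of borane 21 | C=C(C(=O)OCC[Si](C)(C)C)[C@@H](C/C=C(\I)C)[C@H](OC(=O)C(C)=C)C/C(=C/CCO)COCc1ccc(OC)cc1
F10 | step 14 | primary alkyl iodide from F9 | C=C(C(=O)OCC[Si](C)(C)C)[C@@H](C/C=C(\I)C)[C@H](OC(=O)C(C)=C)C/C(=C/CCI)COCc1ccc(OC)cc1
F11 | step 14 | alkylzinc iodide from F10 | C=C(C(=O)OCC[Si](C)(C)C)[C@@H](C/C=C(\I)C)[C@H](OC(=O)C(C)=C)C/C(=C/CC[Zn]I)COCc1ccc(OC)cc1
F12 | step 16 | open-chain allylic alcohol from F10 | C=C(C(=O)OCC[Si](C)(C)C)[C@@H](C/C=C(\I)C)[C@H](OC(=O)C(C)=C)C/C(=C/CCI)CO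
F13 | step 16 | open-chain epoxy alcohol | C=C(C(=O)OCC[Si](C)(C)C)[C@@H](C/C=C(\I)C)[C@H](OC(=O)C(C)=C)C[C@@]1(CO)O[C@@H]1CCI
F14 | step 16 | open-chain epoxy acetate | C=C(C(=O)OCC[Si](C)(C)C)[C@@H](C/C=C(\I)C)[C@H](OC(=O)C(C)=C)C[C@@]1(COC(C)=O)O[C@@H]1CCI
F15 | step 16 | alkylzinc iodide from F14 | C=C(C(=O)OCC[Si](C)(C)C)[C@@H](C/C=C(\I)C)[C@H](OC(=O)C(C)=C)C[C@@]1(COC(C)=O)O[C@@H]1CC[Zn]I
F16 | step 8 | 2-(trimethylsilyl)ethyl (2Z)-2-(bromomethyl)-5-[(tert-butyldimethylsilyl)oxy]pent-2-enoate | BrC/C(C(=O)OCC[Si](C)(C)C)=C\CCO[Si](C)(C)C(C)(C)C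
F17 | step 8 | enantiomer of alcohol 15 (3S,4S) | C=C(C(=O)OCC[Si](C)(C)C)[C@H](CCO[Si](C)(C)C(C)(C)C)[C@@H](O)C/C(=C/I)COCc1ccc(OC)cc1
A1 | alternative 1 | ten-membered diene with C2 phenylsulfonyl group, product of the allylic alkylation | CC[Si](CC)(CC)O[C@@H]1C/C(COCc2ccc(OC)cc2)=C/[C@H](S(=O)(=O)c2ccccc2)C/C(C)=C\[C@@H](O[Si](C)(C)C(C)(C)C)[C@@H]1CC(=O)OC(C)(C)C
A2 | alternative 2 | protected 1,10-epoxy ten-membered ring with C7 2-propenyl unit, product of the ylide ring closure | CC[Si](CC)(CC)O[C@@H]1C[C@@]2(COCc3ccc(OC)cc3)O[C@@H]2CC/C(C)=C\[C@@H](O[Si](C)(C)C(C)(C)C)[C@@H]1C(=C)CO[Si](C)(C)C(C)(C)C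
A3 | alternative 3 | 8-(methoxymethoxy)-14-[(tert-butyldimethylsilyl)oxy]cyclodeca-1(10),4-dien-6-one, product of the oxy-Cope expansion | COCO[C@@H]1C/C(CO[Si](C)(C)C(C)(C)C)=C/CC/C(C)=C\C(=O)C1
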